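## Retrosynthetic overview

1. Target 18 ⇒ aryltetralin phenol 12: the 8‑O‑4′ side chain is added last (Mitsunobu with ethyl (S)‑lactate, Weinreb amide, aryl Grignard, chelation‑controlled reduction, debenzylation).
2. 12 ⇒ benzylic alcohol 11: Friedel–Crafts closure of the tetralin (C1–C8a), the only ring made; all‑trans under control of C2/C3.
3. 11 ⇒ aldehyde 9 + ring‑B aryl metal; 9 ⇒ acid 5 by ArLi acylation/deoxygenation (ring A) and alkene cleavage.
4. 5 ⇒ Ireland–Claisen [3,3] rearrangement of (R,Z)‑pent‑3‑en‑2‑yl propanoate: forms the C2–C3 (C8–C8′) bond and both methyl stereocentres by 1,3‑chirality transfer from (R)‑but‑3‑yn‑2‑ol.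

Assumption: (R)‑but‑3‑yn‑2‑ol (≥98% ee), ethyl (S)‑lactate, 1‑(benzyloxy)‑4‑bromo‑2‑methoxybenzene and 4‑bromo‑2‑methoxyphenol are purchased.

Target stereochemistry as read from the SMILES: tetralin (1S,2S,3R) = all‑trans; side chain (1S,2R) = erythro.

## Route

**Step 1**
Reactants: 1, (R)‑but‑3‑yn‑2‑ol
Product: 2, (R)‑pent‑3‑yn‑2‑ol
Conditions: n‑BuLi (2.1 equiv), THF, −78 → −20 °C; MeI (1.05 equiv), −78 °C → rt
Reagents that add atoms: iodomethane, CI
Why: Alkylation of the alkoxide/acetylide dianion occurs at the more nucleophilic acetylide carbon; the carbinol centre is untouched.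

**Step 2**
Reactants: 2, (R)‑pent‑3‑yn‑2‑ol
Product: 3, (2R,3Z)‑pent‑3‑en‑2‑ol
Conditions: H2 (1 atm), Lindlar catalyst, quinoline, pentane, rt
Reagents that add atoms: none
Why: Lindlar semihydrogenation gives the (Z)‑alkene by syn H2 delivery without touching the stereocentre.

**Step 3**
Reactants: 3, (2R,3Z)‑pent‑3‑en‑2‑ol
Product: 4, (2R,3Z)‑pent‑3‑en‑2‑yl propanoate
Conditions: EtCOCl, pyridine, DMAP (cat.), CH2Cl2, 0 °C → rt
Reagents that add atoms: propanoyl chloride, CCC(=O)Cl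
Why: Simple O‑acylation with retention at the carbinol carbon.

**Step 4 (key step)**
Reactants: 4, (2R,3Z)‑pent‑3‑en‑2‑yl propanoate
Product: 5, (2S,3R,4E)‑2,3‑dimethylhex‑4‑enoic acid
Conditions: LDA, THF, −78 °C; TMSCl/Et3N, −78 °C → rt, then 55 °C; aq. NaOH, then HCl
Reagents that add atoms: none
Why: Ireland–Claisen [3,3] rearrangement: LDA/THF gives the E(O)‑enolate (α‑Me cis to the allyloxy O), and the chair with the carbinol Me equatorial and the (Z)‑alkene Me axial transfers the (R)‑carbinol chirality to the 2,3‑syn (2S,3R) acid with a new (E)‑alkene (expected about 9:1 syn:anti; the minor isomer is removed at crystalline 12).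

**Step 5**
Reactants: 5, (2S,3R,4E)‑2,3‑dimethylhex‑4‑enoic acid; 6, 1‑(benzyloxy)‑4‑bromo‑2‑methoxybenzene
Product: 7, (2S,3R,4E)‑1‑[4‑(benzyloxy)‑3‑methoxyphenyl]‑2,3‑dimethylhex‑4‑en‑1‑one
Conditions: 6 (2.3 equiv), n‑BuLi, THF, −78 °C; add 5, −78 → 0 °C; inverse quench into cold 1 M HCl
Reagents that add atoms: none beyond 5 and 6
Why: Aryllithium addition to the lithium carboxylate gives a gem‑dialkoxide that collapses to the ketone only on workup, so there is no over‑addition and no enolisable ketone in base.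

**Step 6**
Reactants: 7
Product: 8, 1‑(benzyloxy)‑4‑[(2R,3S,4E)‑2,3‑dimethylhex‑4‑en‑1‑yl]‑2‑methoxybenzene
Conditions: Et3SiH (4 equiv), TFA, CH2Cl2, 0 °C → rt
Reagents that add atoms: none
Why: Ionic hydrogenation of the electron‑rich aryl ketone via the p‑alkoxybenzyl cation; the 1,2‑disubstituted alkene and benzyl ether are inert, and fast hydride capture preserves the adjacent centre (descriptors change by CIP only).

**Step 7**
Reactants: 8
Product: 9, (2S,3R)‑4‑[4‑(benzyloxy)‑3‑methoxyphenyl]‑2,3‑dimethylbutanal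
Conditions: OsO4 (2 mol%), NaIO4 (4 equiv), 2,6‑lutidine, dioxane/H2O 3:1, rt; use crude
Reagents that add atoms: osmium tetroxide, O=[Os](=O)(=O)=O, with sodium periodate, [Na+].[O-]I(=O)(=O)=O (carbonyl O)
Why: Lemieux–Johnson cleavage removes the propenyl terminus as acetaldehyde and spares the electron‑rich arene (unlike ozone); buffered conditions avoid α‑epimerisation.

**Step 8**
Reactants: 9; 10, 4‑bromo‑2‑methoxyphenol
Product: 11, (1RS,2S,3R)‑4‑[4‑(benzyloxy)‑3‑methoxyphenyl]‑1‑(4‑hydroxy‑3‑methoxyphenyl)‑2,3‑dimethylbutan‑1‑ol (C1 epimers)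
Conditions: 10 (1.5 equiv), i‑PrMgCl (1 equiv per ArBr), THF, 0 °C; n‑BuLi (2 equiv per ArBr), −20 °C; then 9, −40 → 0 °C
Reagents that add atoms: none beyond 9 and 10
Why: Deprotonation then Br–Mg exchange via a lithium magnesiate metalates the unprotected bromophenol, and this weakly basic aryl nucleophile adds to the aldehyde; the C1 configuration is irrelevant because it is ionised next.

**Step 9**
Reactants: 11
Product: 12, 4‑[(1S,2S,3R)‑7‑(benzyloxy)‑6‑methoxy‑2,3‑dimethyl‑1,2,3,4‑tetrahydronaphthalen‑1‑yl]‑2‑methoxyphenol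
Conditions: TFA (5 equiv), CH2Cl2 (0.01 M), −20 → 0 °C
Reagents that add atoms: none
Why: Intramolecular Friedel–Crafts alkylation: the p‑hydroxybenzyl (quinone‑methide) cation is attacked by ring A para to its OMe through a chair‑like transition state with aryl and both methyls pseudo‑equatorial, giving the all‑trans (1S) tetralin from both C1 epimers.

**Step 10**
Reactants: 12; 13, ethyl (S)‑lactate
Product: 14, ethyl (2R)‑2‑{4‑[(1S,2S,3R)‑7‑(benzyloxy)‑6‑methoxy‑2,3‑dimethyl‑1,2,3,4‑tetrahydronaphthalen‑1‑yl]‑2‑methoxyphenoxy}propanoate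
Conditions: PPh3, DIAD, THF, 0 °C → rt
Reagents that add atoms: none beyond 12 and 13
Why: Mitsunobu etherification of the only free phenol proceeds by clean SN2 inversion of the lactate carbinol, (S) → (R).

**Step 11**
Reactants: 14
Product: 15, (2R)‑2‑{4‑[(1S,2S,3R)‑7‑(benzyloxy)‑6‑methoxy‑2,3‑dimethyl‑1,2,3,4‑tetrahydronaphthalen‑1‑yl]‑2‑methoxyphenoxy}‑N‑methoxy‑N‑methylpropanamide
Conditions: MeNH(OMe)·HCl, i‑PrMgCl, THF, −20 → 0 °C
Reagents that add atoms: N,O‑dimethylhydroxylamine hydrochloride, CNOC.Cl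
Why: Direct aminolysis by the weakly basic magnesium amide gives the Weinreb amide without enolising the α‑aryloxy centre.

**Step 12**
Reactants: 15; 6 (as its Grignard reagent)
Product: 16, (2R)‑1‑[4‑(benzyloxy)‑3‑methoxyphenyl]‑2‑{4‑[(1S,2S,3R)‑7‑(benzyloxy)‑6‑methoxy‑2,3‑dimethyl‑1,2,3,4‑tetrahydronaphthalen‑1‑yl]‑2‑methoxyphenoxy}propan‑1‑one
Conditions: ArMgBr (from 6, Mg, THF; 1.5 equiv), THF, 0 °C; aq. NH4Cl; use promptly
Reagents that add atoms: none beyond 15 and 6
Why: Weinreb ketone synthesis: the stable chelated tetrahedral intermediate prevents over‑addition and keeps the α‑centre non‑enolisable until workup.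

**Step 13**
Reactants: 16
Product: 17, (1S,2R)‑1‑[4‑(benzyloxy)‑3‑methoxyphenyl]‑2‑{4‑[(1S,2S,3R)‑7‑(benzyloxy)‑6‑methoxy‑2,3‑dimethyl‑1,2,3,4‑tetrahydronaphthalen‑1‑yl]‑2‑methoxyphenoxy}propan‑1‑ol
Conditions: Zn(BH4)2, Et2O/CH2Cl2, −20 → 0 °C
Reagents that add atoms: none
Why: Cram‑chelate reduction: Zn bridges the carbonyl and aryloxy oxygens and hydride attacks from the H side (anti to Me), giving the anti/erythro (1S,2R) alcohol under control of the lactate‑derived centre.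

**Step 14**
Reactants: 17
Product: 18, (1S,2R)‑1‑(4‑hydroxy‑3‑methoxyphenyl)‑2‑{4‑[(1S,2S,3R)‑7‑hydroxy‑6‑methoxy‑2,3‑dimethyl‑1,2,3,4‑tetrahydronaphthalen‑1‑yl]‑2‑methoxyphenoxy}propan‑1‑ol (target)
Conditions: H2 (1 atm), 10% Pd/C, EtOAc, rt, monitored and stopped at full debenzylation
Reagents that add atoms: none
Why: Neutral hydrogenolysis cleaves both aryl benzyl ethers faster than the secondary benzylic C–OH; no stereocentre is affected.

## Compound list

1 | (R)‑but‑3‑yn‑2‑ol | C[C@@H](O)C#C | starting material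
2 | (R)‑pent‑3‑yn‑2‑ol | C[C@@H](O)C#CC | intermediate
3 | (2R,3Z)‑pent‑3‑en‑2‑ol | C[C@@H](O)/C=C\C | intermediate
4 | (2R,3Z)‑pent‑3‑en‑2‑yl propanoate | C[C@@H](OC(=O)CC)/C=C\C | intermediate
5 | (2S,3R,4E)‑2,3‑dimethylhex‑4‑enoic acid | OC(=O)[C@@H](C)[C@H](C)/C=C/C | intermediate
6 | 1‑(benzyloxy)‑4‑bromo‑2‑methoxybenzene | COc1cc(Br)ccc1OCc1ccccc1 | starting material
7 | (2S,3R,4E)‑1‑[4‑(benzyloxy)‑3‑methoxyphenyl]‑2,3‑dimethylhex‑4‑en‑1‑one | COc1cc(C(=O)[C@@H](C)[C@H](C)/C=C/C)ccc1OCc1ccccc1 | intermediate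
8 | 1‑(benzyloxy)‑4‑[(2R,3S,4E)‑2,3‑dimethylhex‑4‑en‑1‑yl]‑2‑methoxybenzene | COc1cc(C[C@@H](C)[C@H](C)/C=C/C)ccc1OCc1ccccc1 | intermediate
9 | (2S,3R)‑4‑[4‑(benzyloxy)‑3‑methoxyphenyl]‑2,3‑dimethylbutanal | COc1cc(C[C@@H](C)[C@H](C)C=O)ccc1OCc1ccccc1 | intermediate
10 | 4‑bromo‑2‑methoxyphenol | COc1cc(Br)ccc1O | starting material
11 | (1RS,2S,3R)‑4‑[4‑(benzyloxy)‑3‑methoxyphenyl]‑1‑(4‑hydroxy‑3‑methoxyphenyl)‑2,3‑dimethylbutan‑1‑ol | COc1cc(C[C@@H](C)[C@H](C)C(O)c2ccc(O)c(OC)c2)ccc1OCc1ccccc1 | intermediate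
12 | 4‑[(1S,2S,3R)‑7‑(benzyloxy)‑6‑methoxy‑2,3‑dimethyl‑1,2,3,4‑tetrahydronaphthalen‑1‑yl]‑2‑methoxyphenol | COc1cc([C@H]2c3cc(OCc4ccccc4)c(OC)cc3C[C@@H](C)[C@@H]2C)ccc1O | intermediate
13 | ethyl (S)‑lactate | CCOC(=O)[C@H](C)O | starting material
14 | ethyl (2R)‑2‑aryloxypropanoate of 12 | CCOC(=O)[C@@H](C)Oc1ccc([C@H]2c3cc(OCc4ccccc4)c(OC)cc3C[C@@H](C)[C@@H]2C)cc1OC | intermediate
15 | (2R)‑Weinreb amide | CON(C)C(=O)[C@@H](C)Oc1ccc([C@H]2c3cc(OCc4ccccc4)c(OC)cc3C[C@@H](C)[C@@H]2C)cc1OC | intermediate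
16 | (2R)‑α‑aryloxy aryl ketone | COc1cc(C(=O)[C@@H](C)Oc2ccc([C@H]3c4cc(OCc5ccccc5)c(OC)cc4C[C@@H](C)[C@@H]3C)cc2OC)ccc1OCc1ccccc1 | intermediate
17 | (1S,2R)‑erythro alcohol, bis‑benzyl ether | COc1cc([C@H](O)[C@@H](C)Oc2ccc([C@H]3c4cc(OCc5ccccc5)c(OC)cc4C[C@@H](C)[C@@H]3C)cc2OC)ccc1OCc1ccccc1 | intermediate
18 | CID53359464 | COc1cc([C@H](O)[C@@H](C)Oc2ccc([C@H]3c4cc(O)c(OC)cc4C[C@@H](C)[C@@H]3C)cc2OC)ccc1O | target

## Summary

Total steps: 14. Longest linear sequence: 14 (1 → 18).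

Steps most likely to fail:

1. **Step 4 (Ireland–Claisen).** The syn:anti ratio depends on enolate geometry, and the minor diastereomer travels with the material until 12. Fallback: Johnson orthoester Claisen of 3 with MeC(OEt)3 (sets one methyl centre by the same chirality transfer), alkene cleavage/NaBH4 to the β‑methyl‑γ‑butyrolactone, trans‑selective lactone α‑methylation (LDA, MeI), then ArLi opening, deoxygenation and oxidation to rejoin at 9.
2. **Step 8 (unprotected bromophenol metalation with an epimerisable aldehyde).** Exchange may be incomplete or the aldehyde may epimerise. Fallback: use the TBS ether of 10 with ordinary Br/Li exchange, cyclise as in step 9 and remove the silyl group with TBAF afterwards (one extra step).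
3. **Step 13 (chelation‑controlled reduction).** The erythro:threo ratio may be low, and ketone 16 can racemise at C2. Fallback: reduce under Felkin control (L‑Selectride) to the threo alcohol and invert the benzylic carbinol by Mitsunobu (p‑nitrobenzoic acid) and methanolysis before debenzylation.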